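## Retrosynthetic overview

1. Numbering (germacrane) used throughout: C1(H)=C10(CH3), C2, C3, C4(CH3)–C5 oxirane, C6 (O-cinnamoyl), C7 (isopropyl), C8 (OH), C9 (CH2).
2. Last disconnection is C9–C10. The ring array HO–C8–C9H2–C10(CH3)=C1H, a homoallylic alcohol whose trisubstituted (E)-alkene lies in the ten-membered ring, is the retron of a nickel-catalysed reductive coupling of the methyl alkyne C1≡C10 with the monosubstituted oxirane C8–C9. The cis-fused three-membered 4,5-oxirane (C3 and C6 on the same side) bends the open chain so that C9 and C10 can meet.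
3. The open-chain bis-epoxy alkynyl cinnamate is reached by esterification at C6–O, hydroxyl-directed epoxidation of a (Z)-allylic alcohol (C4, C5), chlorohydrin closure (oxirane C8–C9) and 1,3-anti reduction (C8) of a chloromethyl ketone made from a Weinreb amide.
4. C6–C7 comes from an Evans syn-aldol of an isovaleryl oxazolidinone with (2Z)-3-methyloct-2-en-6-ynal. Its (Z)-alkene (C4=C5) comes from a Negishi coupling (bond C3–C4) of (2Z)-3-iodobut-2-en-1-ol with pent-3-yn-1-ylzinc iodide.
5. Ring order: oxirane C8–C9 (step 10), oxirane C4–C5 (step 11), ten-membered carbocycle last (step 13). No protecting group is used.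

Key step: step 13

## Route

Step 1
Reactants: 1 but-2-yn-1-ol
Product: 2 (2Z)-3-iodobut-2-en-1-ol
Conditions: NaAlH2(OCH2CH2OCH3)2 (Red-Al, 1.5 equiv), THF, 0 °C to rt; EtOAc quench; I2 (1.5 equiv), THF, −78 °C to 0 °C
Reagents that add atoms: iodine, [I][I]
Why: Trans-hydroalumination of a propargylic alcohol, in which the alkoxy-aluminate delivers hydride to C2 and the five-membered oxa-aluminacycle holds aluminium cis to CH2OH, followed by iodinolysis with retention, should give the (Z)-vinyl iodide.

Step 2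
Reactants: 3 pent-3-yn-1-ol
Product: 4 5-iodopent-2-yne
Conditions: I2, PPh3, imidazole, CH2Cl2, 0 °C to rt
Reagents that add atoms: iodine, [I][I]
Why: Appel-type iodination of a primary alcohol via the alkoxyphosphonium iodide should proceed cleanly, the internal alkyne being inert.

Step 3
Reactants: 4 5-iodopent-2-yne; 2 (2Z)-3-iodobut-2-en-1-ol
Product: 6 (2Z)-3-methyloct-2-en-6-yn-1-ol, via pent-3-yn-1-ylzinc iodide 5 (not isolated)
Conditions: 4, Zn dust (activated with BrCH2CH2Br and Me3SiCl), LiCl, THF, 30 °C; then 2 (0.45 equiv), Pd(OAc)2 (2 mol%), SPhos (4 mol%), THF, rt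
Reagents that add atoms: none
Why: Negishi sp3–sp2 coupling of a homopropargylzinc halide with an alkenyl iodide should occur with retention of alkene geometry and faster than protonolysis by the free hydroxyl (excess 5 covers any loss), placing the C3 chain cis to C6 as the target's cis-oxirane requires.

Step 4
Reactants: 6 (2Z)-3-methyloct-2-en-6-yn-1-ol
Product: 7 (2Z)-3-methyloct-2-en-6-ynal
Conditions: TEMPO (10 mol%), PhI(OAc)2 (1.1 equiv), CH2Cl2, rt
Reagents that add atoms: none
Why: Oxoammonium (TEMPO) oxidation of an allylic alcohol under near-neutral conditions should give the enal without Z to E isomerisation.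

Step 5
Reactants: 8 (4S)-4-benzyl-1,3-oxazolidin-2-one; 9 3-methylbutanoyl chloride
Product: 10 (4S)-4-benzyl-3-(3-methylbutanoyl)-1,3-oxazolidin-2-one
Conditions: Et3N, DMAP (10 mol%), CH2Cl2, 0 °C to rt
Reagents that add atoms: none
Why: DMAP-catalysed N-acylation of the oxazolidinone with an acid chloride is a standard acyl transfer that leaves the stereocentre untouched.

Step 6
Reactants: 10 (4S)-4-benzyl-3-(3-methylbutanoyl)-1,3-oxazolidin-2-one; 7 (2Z)-3-methyloct-2-en-6-ynal
Product: 13 (4S)-4-benzyl-3-[(2S,3R,4Z)-3-hydroxy-5-methyl-2-(propan-2-yl)dec-4-en-8-ynoyl]-1,3-oxazolidin-2-one, via (Z)-dibutylboron enolate 11 (not isolated), via dibutylboron aldolate 12 (not isolated)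
Conditions: Bu2BOTf (1.2 equiv), iPr2NEt (1.4 equiv), CH2Cl2, 0 °C; 7, −78 °C to 0 °C; pH 7 buffer, MeOH, 30% H2O2, 0 °C
Reagents that add atoms: none
Why: Evans syn-aldol, in which the (Z)-boron enolate reacts through a Zimmerman–Traxler chair with the benzyl group of the auxiliary shielding one enolate face, should set C7 and C6 (syn, acyl descriptors 2S,3R) under auxiliary control.

Step 7
Reactants: 13 (4S)-4-benzyl-3-[(2S,3R,4Z)-3-hydroxy-5-methyl-2-(propan-2-yl)dec-4-en-8-ynoyl]-1,3-oxazolidin-2-one
Product: 14 (2S,3R,4Z)-3-hydroxy-N-methoxy-N,5-dimethyl-2-(propan-2-yl)dec-4-en-8-ynamide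
Conditions: MeNH(OMe)·HCl (4 equiv), AlMe3 (4 equiv), CH2Cl2, −20 °C to rt; aqueous KNaC4H4O6 work-up
Reagents that add atoms: N,O-dimethylhydroxylamine hydrochloride, CNOC.Cl
Why: Aluminium amide transamination to the Weinreb amide should be directed to the exocyclic carbonyl by the aluminium alkoxide of the free 3-hydroxyl and proceed without epimerisation at C7.

Step 8
Reactants: 14 (2S,3R,4Z)-3-hydroxy-N-methoxy-N,5-dimethyl-2-(propan-2-yl)dec-4-en-8-ynamide
Product: 16 (3S,4R,5Z)-1-chloro-4-hydroxy-6-methyl-3-(propan-2-yl)undec-5-en-9-yn-2-one, via dilithium tetrahedral adduct 15 (not isolated)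
Conditions: MeLi·LiBr (1.0 equiv), THF/Et2O, −78 °C; ICH2Cl (3 equiv), then MeLi·LiBr (3 equiv) dropwise, −78 °C; aqueous NH4Cl at −78 °C
Reagents that add atoms: chloroiodomethane, ClCI
Why: Addition of chloromethyllithium (lithium carbenoid made by iodine–lithium exchange in the presence of the substrate) to a Weinreb amide should stop at the chelated tetrahedral adduct, which releases the chloromethyl ketone (C9 installed) only on quench.

Step 9
Reactants: 16 (3S,4R,5Z)-1-chloro-4-hydroxy-6-methyl-3-(propan-2-yl)undec-5-en-9-yn-2-one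
Product: 17 (2S,3S,4R,5Z)-1-chloro-6-methyl-3-(propan-2-yl)undec-5-en-9-yne-2,4-diol
Conditions: Me4NBH(OAc)3 (5 equiv), MeCN/AcOH (1:1), −30 °C
Reagents that add atoms: none
Why: Evans–Saksena reduction, in which the C6 hydroxyl binds boron and delivers hydride intramolecularly through a chair transition state, should set C8 as the 1,3-anti diol.

Step 10
Reactants: 17 (2S,3S,4R,5Z)-1-chloro-6-methyl-3-(propan-2-yl)undec-5-en-9-yne-2,4-diol
Product: 18 (3S,4R,5Z)-2,6-dimethyl-3-[(2S)-oxiran-2-yl]undec-5-en-9-yn-4-ol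
Conditions: K2CO3 (2 equiv), MeOH, 0 °C to rt
Reagents that add atoms: none
Why: Base-mediated chlorohydrin closure (intramolecular Williamson, 3-exo-tet) by the vicinal C8 alkoxide should outrun tetrahydrofuran formation by the C6 hydroxyl and leaves C8 unchanged because its C–O bond is not broken.

Step 11
Reactants: 18 (3S,4R,5Z)-2,6-dimethyl-3-[(2S)-oxiran-2-yl]undec-5-en-9-yn-4-ol
Product: 19 (1S,2S)-3-methyl-1-[(2R,3S)-3-methyl-3-(pent-3-yn-1-yl)oxiran-2-yl]-2-[(2S)-oxiran-2-yl]butan-1-ol
Conditions: mCPBA (1.2 equiv), NaHCO3, CH2Cl2, 0 °C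
Reagents that add atoms: meta-chloroperoxybenzoic acid, O=C(OO)c1cccc(Cl)c1
Why: Hydroxyl-directed Prilezhaev (Henbest) epoxidation should give the threo epoxy alcohol (4S,5R), because allylic 1,3-strain with the cis C3 methylene holds H6 in the alkene plane and the peracid is delivered to the face bearing the hydroxyl, the syn addition keeping C3 and C6 cis.

Step 12
Reactants: 19 (1S,2S)-3-methyl-1-[(2R,3S)-3-methyl-3-(pent-3-yn-1-yl)oxiran-2-yl]-2-[(2S)-oxiran-2-yl]butan-1-ol; 20 (E)-cinnamic anhydride
Product: 21 (1S,2R)-3-methyl-1-[(2R,3S)-3-methyl-3-(pent-3-yn-1-yl)oxiran-2-yl]-2-[(2S)-oxiran-2-yl]butyl (2E)-3-phenylprop-2-enoate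
Conditions: 20 (1.5 equiv), Et3N, DMAP (20 mol%), CH2Cl2, 0 °C to rt
Reagents that add atoms: none
Why: DMAP-catalysed acyl transfer (Steglich-type esterification) to the secondary alcohol under amine base avoids alkoxide formation and hence Payne rearrangement or oxirane opening.

Step 13
Reactants: 21 (1S,2R)-3-methyl-1-[(2R,3S)-3-methyl-3-(pent-3-yn-1-yl)oxiran-2-yl]-2-[(2S)-oxiran-2-yl]butyl (2E)-3-phenylprop-2-enoate
Product: 24 (1R,2S,3R,4R,6E,10S)-4-hydroxy-6,10-dimethyl-3-(propan-2-yl)-11-oxabicyclo[8.1.0]undec-6-en-2-yl (2E)-3-phenylprop-2-enoate, via oxanickelacyclohexene 22 (not isolated), via diethylborinate 23 (not isolated)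
Conditions: Ni(cod)2 (20 mol%), PBu3 (40 mol%), Et3B (4 equiv), THF, rt, syringe-pump addition of 21 to a final 0.005 M; aqueous NaHCO3, air
Reagents that add atoms: none
Why: Zerovalent nickel (Ni(cod)2/PBu3) binds the C1≡C10 alkyne and opens the monosubstituted oxirane at its CH2 terminus (C9), forming the C9–C10 bond by syn carbometalation to give an oxanickelacyclohexene of divalent nickel (Ni–C1=C10–C9–C8–O); Et3B then takes the oxygen, passes ethyl to nickel, and beta-hydride elimination followed by C–H reductive elimination puts hydrogen on C1 cis to C9, releasing ethene and zerovalent nickel. The closest known reaction type is the nickel-catalysed reductive coupling of alkynes with terminal epoxides (Ni(cod)2, PBu3, Et3B), known between two molecules, for five- and six-membered rings and for a fourteen-membered macrolactone closed in the endo mode; here it is applied to a ten-membered carbocycle. The ten-membered ring closes endo on both partners: endo-dig at the alkyne (bond to the distal carbon C10) and endo opening of the oxirane at its distal carbon C9, the C8–O bond staying intact. No stereocentre is made or touched, C8 keeping the configuration of the oxirane, and the (E)-geometry of C1=C10 follows from cis addition of H and C9 across the alkyne. The step needs chemoselection for the terminal over the trisubstituted oxirane (secured by the SN2-like oxidative addition, open only to the unhindered CH2) and over the cinnamate alkene, and regioselection for C10 over C1 (favoured by the small methyl group on C10 and by closing a ten-membered ring with an endocyclic alkene instead of a nine-membered ring with an exocyclic ethylidene). High dilution should suppress alkyne oligomerisation, and the cis-4,5-oxirane acts as a turn that brings C9 and C10 together.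

## Compound list

1 | but-2-yn-1-ol | CC#CCO | starting material
2 | (2Z)-3-iodobut-2-en-1-ol | C/C(I)=C/CO | intermediate
3 | pent-3-yn-1-ol | CC#CCCO | starting material
4 | 5-iodopent-2-yne | CC#CCCI | intermediate
5 | pent-3-yn-1-ylzinc iodide | CC#CCC[Zn]I | intermediate
6 | (2Z)-3-methyloct-2-en-6-yn-1-ol | CC#CCC/C(C)=C\CO | intermediate
7 | (2Z)-3-methyloct-2-en-6-ynal | CC#CCC/C(C)=C\C=O | intermediate
8 | (4S)-4-benzyl-1,3-oxazolidin-2-one | O=C1N[C@@H](Cc2ccccc2)CO1 | starting material
9 | 3-methylbutanoyl chloride | CC(C)CC(Cl)=O | starting material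
10 | (4S)-4-benzyl-3-(3-methylbutanoyl)-1,3-oxazolidin-2-one | CC(C)CC(=O)N1[C@@H](Cc2ccccc2)COC1=O | intermediate
11 | (Z)-dibutylboron enolate of 10 | CC(C)/C=C(\OB(CCCC)CCCC)N1[C@@H](Cc2ccccc2)COC1=O | intermediate
12 | dibutylboron aldolate of 13 | CC#CCC/C(C)=C\[C@@H](OB(CCCC)CCCC)[C@H](C(C)C)C(=O)N1[C@@H](Cc2ccccc2)COC1=O | intermediate
13 | (4S)-4-benzyl-3-[(2S,3R,4Z)-3-hydroxy-5-methyl-2-(propan-2-yl)dec-4-en-8-ynoyl]-1,3-oxazolidin-2-one | CC#CCC/C(C)=C\[C@@H](O)[C@H](C(C)C)C(=O)N1[C@@H](Cc2ccccc2)COC1=O | intermediate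
14 | (2S,3R,4Z)-3-hydroxy-N-methoxy-N,5-dimethyl-2-(propan-2-yl)dec-4-en-8-ynamide | CC#CCC/C(C)=C\[C@@H](O)[C@H](C(C)C)C(=O)N(C)OC | intermediate
15 | dilithium tetrahedral adduct of 14 with chloromethyllithium | CC#CCC/C(C)=C\[C@@H](O[Li])[C@H](C(C)C)C(CCl)(O[Li])N(C)OC | intermediate
16 | (3S,4R,5Z)-1-chloro-4-hydroxy-6-methyl-3-(propan-2-yl)undec-5-en-9-yn-2-one | CC#CCC/C(C)=C\[C@@H](O)[C@H](C(C)C)C(=O)CCl | intermediate
17 | (2S,3S,4R,5Z)-1-chloro-6-methyl-3-(propan-2-yl)undec-5-en-9-yne-2,4-diol | CC#CCC/C(C)=C\[C@@H](O)[C@H](C(C)C)[C@H](O)CCl | intermediate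
18 | (3S,4R,5Z)-2,6-dimethyl-3-[(2S)-oxiran-2-yl]undec-5-en-9-yn-4-ol | CC#CCC/C(C)=C\[C@@H](O)[C@H](C(C)C)[C@H]1CO1 | intermediate
19 | (1S,2S)-3-methyl-1-[(2R,3S)-3-methyl-3-(pent-3-yn-1-yl)oxiran-2-yl]-2-[(2S)-oxiran-2-yl]butan-1-ol | CC#CCC[C@]1(C)O[C@@H]1[C@@H](O)[C@H](C(C)C)[C@H]1CO1 | intermediate
20 | (E)-cinnamic anhydride | O=C(/C=C/c1ccccc1)OC(=O)/C=C/c1ccccc1 | starting material
21 | (1S,2R)-3-methyl-1-[(2R,3S)-3-methyl-3-(pent-3-yn-1-yl)oxiran-2-yl]-2-[(2S)-oxiran-2-yl]butyl (2E)-3-phenylprop-2-enoate | CC#CCC[C@]1(C)O[C@@H]1[C@@H](OC(=O)/C=C/c1ccccc1)[C@H](C(C)C)[C@H]1CO1 | intermediate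
22 | oxanickelacyclohexene of divalent nickel (PBu3 on Ni; Ni bound to C1 and to the C8 oxygen) | C/C1=C(\CC[C@]2(C)O[C@@H]2[C@@H](OC(=O)/C=C/c2ccccc2)[C@H](C(C)C)[C@H](O3)C1)/[Ni]3P(CCCC)(CCCC)CCCC | intermediate
23 | O-diethylboryl ether (diethylborinate) of 24 at the C8 oxygen | C/C1=C\CC[C@]2(C)O[C@@H]2[C@@H](OC(=O)/C=C/c2ccccc2)[C@H](C(C)C)[C@H](OB(CC)CC)C1 | intermediate
24 | (1R,2S,3R,4R,6E,10S)-4-hydroxy-6,10-dimethyl-3-(propan-2-yl)-11-oxabicyclo[8.1.0]undec-6-en-2-yl (2E)-3-phenylprop-2-enoate; germacrane numbering 1(10)E,4S,5R,6S,7R,8R | C/C1=C\CC[C@]2(C)O[C@@H]2[C@@H](OC(=O)/C=C/c2ccccc2)[C@H](C(C)C)[C@H](O)C1 | target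

## Step count and risks

Total step count: 13. Longest linear sequence: 11 steps (steps 2, 3, 4, 6, 7, 8, 9, 10, 11, 12, 13 from 3; the same length from 1 through step 1).

Steps most likely to fail:

1. Step 13. The ring closure may stall through binding of zerovalent nickel to the electron-poor cinnamate alkene or reductive coupling at that enoate, may close in the exo mode at C1, or may give way to intermolecular oligomerisation. Fallback, setting out from 19 and coming back at 24: 19 would be esterified with (diethoxyphosphoryl)acetic acid (DCC, DMAP, CH2Cl2) to the phosphonoacetate ester F1. The enoate-free F1 would be cyclised under the conditions of step 13 to the macrocyclic phosphonoacetate F2. A Horner–Wadsworth–Emmons olefination of F2 with benzaldehyde (LiCl, DBU, MeCN) would then build the (E)-cinnamate after the ring is closed and give 24.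

2. Step 8. The carbenoid may decompose before it adds, and the lithium aldolate of the unprotected hydroxy amide may undergo retro-aldol cleavage or react incompletely. Fallback, setting out from 14 and coming back at 18: 14 would be treated with (phenylsulfanyl)methyllithium (thioanisole, n-BuLi, DABCO, THF, 0 °C to −78 °C), a stable C1 nucleophile, to give the alpha-phenylsulfanyl ketone F3. Reduction with Me4NBH(OAc)3 would give the anti-diol sulfide F4. S-methylation with Me3OBF4 (CH2Cl2) would give the sulfonium salt F5, which K2CO3 in MeOH should close to 18 with loss of methyl phenyl sulfide.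

3. Step 12. Acylation of the congested C6 carbinol, flanked by the oxirane and the branched C7, may be slow, which would leave time for base-induced epoxide migration or opening of an oxirane. Fallback, setting out from 18 and coming back at 21: the order would be reversed. 18 would be acylated with 20 (Et3N, DMAP) to the allylic cinnamate F6, where no epoxide can migrate. F6 would then be epoxidised with mCPBA/NaHCO3, the electron-poor cinnamate alkene staying untouched. Face selection would rest on the allylic 1,3-strain conformer, the peracid approaching anti to the branched C7 substituent, to give 21.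

Further compounds
F1 | step 13 | (1S,2R)-3-methyl-1-[(2R,3S)-3-methyl-3-(pent-3-yn-1-yl)oxiran-2-yl]-2-[(2S)-oxiran-2-yl]butyl 2-(diethoxyphosphoryl)acetate | CC#CCC[C@]1(C)O[C@@H]1[C@@H](OC(=O)CP(=O)(OCC)OCC)[C@H](C(C)C)[C@H]1CO1
F2 | step 13 | (1R,2S,3R,4R,6E,10S)-4-hydroxy-6,10-dimethyl-3-(propan-2-yl)-11-oxabicyclo[8.1.0]undec-6-en-2-yl 2-(diethoxyphosphoryl)acetate | C/C1=C\CC[C@]2(C)O[C@@H]2[C@@H](OC(=O)CP(=O)(OCC)OCC)[C@H](C(C)C)[C@H](O)C1
F3 | step 8 | (3S,4R,5Z)-4-hydroxy-6-methyl-1-(phenylsulfanyl)-3-(propan-2-yl)undec-5-en-9-yn-2-one | CC#CCC/C(C)=C\[C@@H](O)[C@H](C(C)C)C(=O)CSc1ccccc1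
F4 | step 8 | (2S,3S,4R,5Z)-6-methyl-1-(phenylsulfanyl)-3-(propan-2-yl)undec-5-en-9-yne-2,4-diol | CC#CCC/C(C)=C\[C@@H](O)[C@H](C(C)C)[C@H](O)CSc1ccccc1
F5 | step 8 | [(2S,3S,4R,5Z)-2,4-dihydroxy-6-methyl-3-(propan-2-yl)undec-5-en-9-yn-1-yl](methyl)phenylsulfanium tetrafluoroborate | CC#CCC/C(C)=C\[C@@H](O)[C@H](C(C)C)[C@H](O)C[S+](C)c1ccccc1.F[B-](F)(F)F
F6 | step 12 | (3S,4R,5Z)-2,6-dimethyl-3-[(2S)-oxiran-2-yl]undec-5-en-9-yn-4-yl (2E)-3-phenylprop-2-enoate | CC#CCC/C(C)=C\[C@@H](OC(=O)/C=C/c1ccccc1)[C@H](C(C)C)[C@H]1CO1
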